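## Structural features

The target joins five oxygenated benzene rings (A to E) through three small units: an α-aryl-β-hydroxy ketone chain between rings A and B, a cis-fused 2,6-diaryl-3,7-dioxabicyclo[3.3.0]octane (furofuran) between rings B and D, and a 2,3-dihydrobenzofuran whose benzo ring is ring D and whose C2 carries ring E. Ring B is a guaiacol with the ketone chain ortho and the furofuran para to its hydroxyl. Ring D carries the furofuran carbon para to the ring oxygen O1 and a methoxy group at C7 next to it. The stereocenters fall into three separate groups: the ketone α-carbon (S); the four contiguous centres C1, C2, C5, C6 of the bicycle (1R,2S,5R,6S, both aryl groups exo); and C2/C3 of the dihydrobenzofuran (2S,3S), which are cis and therefore the less stable arrangement. The ketone α-carbon is doubly activated and carries a β-hydroxyl, so base threatens epimerisation, retro-aldol loss of formaldehyde and dehydration, and acid threatens cyclodehydration with the neighbouring ring B phenol. The three benzylic ether carbons para to oxygen (C2 and C6 of the bicycle, C2 of the dihydrobenzofuran) ionise in acid and can epimerise, and the free phenols are easily oxidised. The real difficulty is therefore the cis ring, the labile ketone centre, and a protecting-group order that keeps the last steps neither basic nor strongly acidic. The key step exploits ring D: C7a (with O1), C7 (OMe), C6, C5 (with its one-carbon substituent), C4 and C3a map onto C3 (with its oxygen), C4, C5, C6 of a 2-pyrone plus the two carbons of a terminal alkyne that is tied to the pyrone 3-oxygen through the future C2 and C3.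

## Logic of the disconnections

51 to 50: the four Si–O bonds are cut last in the forward sense. All phenols and the ring D primary alcohol are carried as one kind of silyl ether, so a single non-basic fluoride treatment ends the synthesis. The demand is that every earlier step tolerates aryl and alkyl silyl ethers.

50 to 49 to 48: the ketone is traced to the benzylic alcohol and the 1,3-diol to a cyclic acetal. The α-carbon is configurationally safe while its neighbour is a carbinol, so it can be set early by an auxiliary. The forward oxidation must distinguish the benzylic from the primary hydroxyl and must be neutral.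

48 to 47: both benzylic C–O bonds of the bicycle (C2–O3 and C6–O7) are cut to give a tetraol. Both benzylic carbons are para to oxygen and can be closed by ionisation, so four stereocenters reduce to the two central ones (C1, C5). The forward closure must be kinetic and exo-selective, under acid mild enough for the acetonide and the cis ring.

47 to 46 to 44 + 37: the diol is traced to a lactone (C8 carbonyl) and the C1–C2 bond is cut as an aldol. On the lactone ring the C1 substituent must be trans to that at C5, which is the normal result of enolate attack anti to the β-substituent. This joins the ring A/B half to the ring D/E half. The demand is enolisation next to a free carbinol and an aldehyde partner that already carries the protected side chain.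

44 to 42 to 40 + 21: the lactone is traced to an imide ester and the C5–C6 bond is cut as an auxiliary-controlled aldol. C4, C5, C1 and C8 are a succinate whose two α-carbons are the natural nucleophiles toward the two aryl aldehydes. The absolute configuration comes from a recoverable auxiliary. The forward steps need selective enolisation and selective reduction of the imide beside the ester.

37 to 35 to 34 to 33 to 31 + 22: the formyl carbon is traced to bromine, the acetal to the diol, the diol to the imide, and the bond between the aryl-bearing carbon and the ring A carbinol carbon is cut as a second auxiliary aldol. This sets the future ketone α-centre at the alcohol oxidation level. The bromide must stay inert through aldol, reduction and acetalisation.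

31 to 28 + 29, and 28 to 27 to 26 to 25 to 23 + 24: the N-acyl bond is cut, the carboxyl is traced to an allyl group, and the aryl–allyl bond to a [3,3] shift of an allyl ether. The phenol oxygen of a commercial bromophenol thus places every substituent of ring B.

21 to 20 to 18: the aldehyde is traced to its dimethyl acetal and the aryl silyl ether to an aryl ester. The electron-poor ester is wanted while the benzylic C–O bond is made and heated, and the silyl ether afterwards. The exchange is placed where no other hydroxyl is free.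

18 to 16 (key): the two aryl C–C bonds C7a–C3a and C5–C4 of the benzofuran are cut and CO2 is added back. This removes ring D and the five-membered ring at once and leaves an open-chain ether whose two stereocenters can be set by acyclic chemistry. The forward step must be neutral and must not need a temperature that breaks the benzylic C–O bond.

16 to 9 + 15: the ether C–O bond at the benzylic carbon is cut. The oxygen stays on the pyrone, so the forward step is a substitution with inversion at a secondary benzylic carbinol, and the ring E oxygen must be acylated to suppress ionisation.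

9 to 5 + 7, then 5 to 4 to 3 to 2 to 1, and 7 to 6: the C1–C2 bond of the butynyl chain is cut as the addition of a chiral allenylmetal to an aldehyde, which gives the anti relation that inversion then turns into syn. The reagent is traced to a resolved propargylic alcohol.

15 to 13 to 12 to 11 to 10: the C3–O bond is traced to C3–Br and C3–H, and the acetal to an aldehyde made by oxidation of the 6-methyl group of a commercial pyrone.

40 to 38 + 39, and 22 to 6: simple N-acylation and O-silylation of commercial materials.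

## Other disconnections considered

Alternative 1: The cut is at two neighbouring aryl–carbon bonds of ring D, the aryl–CH2 bond of the future C3 and an aryl–acyl bond at the future oxygen-bearing carbon. In the forward step, fluoride releases an aryne from 5-bromo-3-methoxy-2-(trimethylsilyl)phenyl trifluoromethanesulfonate A1. The carbon of a methyl β-keto ester enolate adds to the aryne carbon remote from the methoxy group, the aryl anion closes onto the ketone, and the four-membered alkoxide fragments to methyl 2-(2-acetyl-5-bromo-3-methoxyphenyl)acetate A2.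
- In its favour: one mild step gives the full substitution pattern of ring D with regiochemistry fixed by the methoxy group. The bromide is a flexible handle for the one-carbon unit, and the acetyl group can become the phenol oxygen by Baeyer–Villiger oxidation.
- Against it here: the step closes no ring and sets no stereocenter. The cis relation then has to be made on an arylacetate whose C3–H is acidic, for instance by carbenoid C–H insertion into a ring E benzyl ether, and a cis 3-carboxylate epimerises readily to trans before it can be reduced. A1 itself takes several steps.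
- Comparison: on precedent and mildness the aryne step is the better of the two. On regiocontrol the two are equal, since both are enforced by the substrate. On structure the chosen plan is stronger, because its stereocenters are set in an open chain with no acidifying group next to C3 and are untouched by a neutral thermal step. Step economy to the ring D aldehyde should be about equal, with more redox adjustments in the alternative.

Alternative 2: The cut is at the two benzylic C–O bonds of the furofuran, leading back to the dibenzylbutanediol (2R,3R)-2-(3-bromo-4-hydroxy-5-methoxybenzyl)-3-(ring D benzyl)butane-1,4-diol A3. In the forward step a high-potential quinone removes hydride from each benzylic CH2 in turn, and each cation is captured by the 1,4-related hydroxyl to give the exo,exo bromophenol furofuran A4.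
- In its favour: the two central stereocenters come from well-behaved alkylation chemistry, no benzylic carbinols have to be made, carried or reduced, and two rings and two stereocenters arise in one step.
- Against it here: the oxidant must choose among several benzylic C–H bonds. C2–H of the dihydrobenzofuran is only protected by the deactivating sulfonate on ring E, and the product ethers are themselves oxidisable. The ring D side is less activated than the free-phenol side, so the reaction may stop after one ring. The sulfonate must later be removed under reductive or strongly basic conditions.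
- Comparison: the stereochemical issue at the benzylic carbons is the same in both plans (kinetic capture of a cation, aryl exo), so they are equal there. The alternative is better on step economy for the bicycle. The chosen plan avoids an oxidant on a substrate rich in electron-rich arenes by ionising hydroxyl groups that are already in place. This alternative is compatible with a pyrone-derived ring D.

Alternative 3: The cut is at both bonds from the ring-fusion carbons to the benzylic carbons. In the forward step the lithiated dithiane of a ring D aldehyde adds in conjugate fashion to (5R)-5-menthyloxyfuran-2(5H)-one A5, anti to the acetal substituent, and the enolate is trapped by a ring B aldehyde to give the trans-2,3-disubstituted menthyloxybutyrolactone A6.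
- In its favour: both C–C bonds and both ring-fusion stereocenters are formed in one convergent step from a cheap chiral four-carbon unit. That is better step economy than two separate aldol reactions with auxiliary attachment and removal, and the reaction class is well established for lignans.
- Against it here: a strong base is needed on a complex dithiane. The dithiane must later be unmasked by oxidative or thiophilic reagents beside electron-rich arenes, and the ketone reduced. Benzyl ethers would have to be removed at the end by hydrogenolysis, which endangers the benzylic C–O bonds. The step contributes nothing to ring D or its cis stereocenters.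
- Comparison: the stereochemical logic (trans lactone, benzylic centres closed by ionisation) equals that of the chosen furofuran assembly. On mechanism the alternative uses umpolung where the chosen route uses natural enolate polarity. As a strategy-bearing step it forms two bonds and two stereocenters but no ring, whereas the pyrone cycloaddition forms two bonds and two rings but no stereocenter, so the two are complementary; the alternative has the better precedent.

Key step: step 12

Remarks on the chemistry (assumptions, one line each):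
- Ring letters: A ketone aryl, B central phenol, D benzo ring of the dihydrobenzofuran, E aryl at its C2. Bicycle numbering: C1 and C5 ring fusion, C2 (ring B side), O3, C4, C6 (ring D side), O7, C8.
- The (1S,2S) ether 16 and the cis (2S,3S) ring of 18 were checked against each other and against the target and need no correction. The one-carbon group at pyrone C6 is carried as a dimethyl acetal instead of a silyloxymethyl group, which saves a reduction, a silylation, a desilylation and an oxidation.
- The lipase is assumed to acylate the (R)-enantiomer of 2 (CH2OTIPS as the large group, ethynyl as the medium group).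
- Abbreviations: TIPS = triisopropylsilyl. D-aryl = (2S,3S)-7-methoxy-2-{3-methoxy-4-[(triisopropylsilyl)oxy]phenyl}-3-{[(triisopropylsilyl)oxy]methyl}-2,3-dihydro-1-benzofuran-5-yl. B-aryl = 3-methoxy-5-[(4R,5S)-4-{3-methoxy-4-[(triisopropylsilyl)oxy]phenyl}-2,2-dimethyl-1,3-dioxan-5-yl]-4-[(triisopropylsilyl)oxy]phenyl.

## Steps

Step 1
Reactants: 1 rac-but-3-yne-1,2-diol
Product: 2 rac-1-[(triisopropylsilyl)oxy]but-3-yn-2-ol
Conditions: TIPSCl, imidazole, CH2Cl2, 0 °C
Reagents that add atoms: triisopropylsilyl chloride, CC(C)[Si](Cl)(C(C)C)C(C)C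
Why: Selective silylation; the bulky chlorosilane reacts at the primary hydroxyl much faster than at the secondary propargylic one.

Step 2
Reactants: 2 rac-1-[(triisopropylsilyl)oxy]but-3-yn-2-ol
Product: 3 (R)-1-[(triisopropylsilyl)oxy]but-3-yn-2-yl acetate
Conditions: immobilised Candida antarctica lipase B, vinyl acetate, MTBE, 30 °C, stopped near half conversion
Reagents that add atoms: vinyl acetate, CC(=O)OC=C
Why: Lipase-catalysed kinetic resolution by transesterification; the enzyme should acylate the enantiomer whose large (CH2OTIPS) and medium (ethynyl) groups fit its pocket, the (R)-alcohol, and the acetate is separated from the remaining (S)-alcohol by chromatography.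

Step 3
Reactants: 3 (R)-1-[(triisopropylsilyl)oxy]but-3-yn-2-yl acetate
Product: 4 (R)-1-[(triisopropylsilyl)oxy]but-3-yn-2-ol
Conditions: K2CO3 (cat.), MeOH, 0 °C
Reagents that add atoms: none
Why: Base-catalysed transesterification removes the acetate without touching the stereocenter, the silyl ether or the alkyne.

Step 4
Reactants: 4 (R)-1-[(triisopropylsilyl)oxy]but-3-yn-2-ol
Product: 5 (R)-1-[(triisopropylsilyl)oxy]but-3-yn-2-yl methanesulfonate
Conditions: MsCl, Et3N, CH2Cl2, −78 → −20 °C
Reagents that add atoms: methanesulfonyl chloride, CS(=O)(=O)Cl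
Why: O-sulfonylation with retention gives the propargylic leaving group needed for the allenylmetal reagent.

Step 5
Reactants: 6 vanillin (4-hydroxy-3-methoxybenzaldehyde)
Product: 7 4-formyl-2-methoxyphenyl pivalate
Conditions: PivCl, Et3N, DMAP (cat.), CH2Cl2, 0 °C → rt
Reagents that add atoms: pivaloyl chloride, CC(C)(C)C(=O)Cl
Why: Acylation of the phenol; the electron-poor ester makes the later benzylic carbon a poor cation and survives organozinc, Mitsunobu and thermal conditions.

Step 6
Reactants: 5 (R)-1-[(triisopropylsilyl)oxy]but-3-yn-2-yl methanesulfonate; 7 4-formyl-2-methoxyphenyl pivalate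
Product: 9 4-[(1R,2S)-1-hydroxy-2-{[(triisopropylsilyl)oxy]methyl}but-3-yn-1-yl]-2-methoxyphenyl pivalate, via allenylzinc reagent 8 (not isolated)
Conditions: Pd(OAc)2 (5 mol %), PPh3 (5 mol %), Et2Zn (3 equiv), THF, −78 → −20 °C
Reagents that add atoms: none
Why: Palladium-catalysed propargylation through an allenylzinc: zerovalent palladium opens the mesylate by anti SN2′ substitution, zinc exchange gives the (M)-allenylzinc 8, and this adds to the aldehyde through a cyclic SE2′ transition state. The mesylate configuration fixes C2 as S and the chair-like transition state places hydroxyl and CH2OTIPS anti, giving (1R,2S).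

Step 7
Reactants: 10 4-methoxy-6-methyl-2H-pyran-2-one
Product: 11 4-methoxy-2-oxo-2H-pyran-6-carbaldehyde
Conditions: SeO2, 1,4-dioxane, 160 °C, sealed tube
Reagents that add atoms: selenium dioxide, O=[Se]=O
Why: Riley oxidation of the vinylogously activated 6-methyl group to the aldehyde, a known transformation of this pyrone.

Step 8
Reactants: 11 4-methoxy-2-oxo-2H-pyran-6-carbaldehyde
Product: 12 6-(dimethoxymethyl)-4-methoxy-2H-pyran-2-one
Conditions: HC(OMe)3, MeOH, p-TsOH (cat.), rt
Reagents that add atoms: trimethyl orthoformate, COC(OC)OC; methanol, CO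
Why: Acid-catalysed acetalisation of an electron-poor aldehyde; the acetal carries the future ring D formyl group through the halogenation, coupling and thermal steps.

Step 9
Reactants: 12 6-(dimethoxymethyl)-4-methoxy-2H-pyran-2-one
Product: 13 3-bromo-6-(dimethoxymethyl)-4-methoxy-2H-pyran-2-one
Conditions: NBS, MeCN, rt, dark
Reagents that add atoms: N-bromosuccinimide, O=C1CCC(=O)N1Br
Why: Electrophilic bromination at C3, the nucleophilic α-carbon of the vinylogous ester flanked by methoxy and carbonyl.

Step 10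
Reactants: 13 3-bromo-6-(dimethoxymethyl)-4-methoxy-2H-pyran-2-one
Product: 15 6-(dimethoxymethyl)-3-hydroxy-4-methoxy-2H-pyran-2-one, via pyrone 3-boronate 14 (not isolated)
Conditions: B2pin2, Pd(dppf)Cl2 (5 mol %), KOAc, 1,4-dioxane, 85 °C; then 30 % H2O2, NaHCO3, THF–H2O, 0 °C
Reagents that add atoms: hydrogen peroxide, OO
Why: Miyaura borylation of the alkenyl bromide followed by oxidation of the C–B bond with retention of position; the boronate is oxidised without isolation to limit protodeboronation.

Step 11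
Reactants: 9 4-[(1R,2S)-1-hydroxy-2-{[(triisopropylsilyl)oxy]methyl}but-3-yn-1-yl]-2-methoxyphenyl pivalate; 15 6-(dimethoxymethyl)-3-hydroxy-4-methoxy-2H-pyran-2-one
Product: 16 4-[(1S,2S)-1-{[6-(dimethoxymethyl)-4-methoxy-2-oxo-2H-pyran-3-yl]oxy}-2-{[(triisopropylsilyl)oxy]methyl}but-3-yn-1-yl]-2-methoxyphenyl pivalate
Conditions: PPh3, DIAD, toluene, 0 °C → rt
Reagents that add atoms: none
Why: Mitsunobu etherification; the acidic enolic 3-hydroxyl of the pyrone displaces the oxyphosphonium group with inversion and turns the anti alcohol into the syn (1S,2S) ether. The pivaloyloxy group on ring E disfavours a benzylic cation and so keeps the substitution SN2.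

Step 12
Reactants: 16 4-[(1S,2S)-1-{[6-(dimethoxymethyl)-4-methoxy-2-oxo-2H-pyran-3-yl]oxy}-2-{[(triisopropylsilyl)oxy]methyl}but-3-yn-1-yl]-2-methoxyphenyl pivalate
Product: 18 4-[(2S,3S)-5-(dimethoxymethyl)-7-methoxy-3-{[(triisopropylsilyl)oxy]methyl}-2,3-dihydro-1-benzofuran-2-yl]-2-methoxyphenyl pivalate, via bridged bicyclic lactone 17 (not isolated)
Conditions: o-dichlorobenzene (0.01 M), BHT (5 mol %), argon, 180 °C, sealed vessel
Reagents that add atoms: none
Why: The pyrone carbons C3 to C6 act as the four-electron diene and the tethered terminal alkyne as the two-electron partner in a thermal [4+2] addition that bonds pyrone C3 to the internal and C6 to the terminal alkyne carbon, giving the 2-oxabicyclo[2.2.2]octadienone 17. Retro-[4+2] loss of CO2 from 17 then aromatises the six-membered ring. The closest known reaction type is the intramolecular Diels–Alder reaction of 2-pyrones with tethered alkynes followed by cycloreversion. Ring D is closed by the cycloaddition–cycloreversion pair (two new aryl C–C bonds), and the five-membered oxygen ring is closed in the fused, type 1 intramolecular mode because the three-atom O–C–C tether links the diene terminus C3 to the proximal alkyne carbon. No lasting stereocenter is formed: the bridgeheads of 17 disappear on aromatisation, so both facial diastereomers of 17 converge on 18. The step needs regioselectivity, and the short tether allows only the fused orientation. It also needs the two existing stereocenters to survive, which the neutral medium, the absence of any acidifying group next to them and the electron-poor pivalate on ring E should secure. The acetal and silyl ether are inert, and high dilution with a radical inhibitor limits intermolecular reaction and polymerisation of the alkyne.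

Step 13
Reactants: 18 4-[(2S,3S)-5-(dimethoxymethyl)-7-methoxy-3-{[(triisopropylsilyl)oxy]methyl}-2,3-dihydro-1-benzofuran-2-yl]-2-methoxyphenyl pivalate
Product: 20 {4-[(2S,3S)-5-(dimethoxymethyl)-7-methoxy-3-{[(triisopropylsilyl)oxy]methyl}-2,3-dihydro-1-benzofuran-2-yl]-2-methoxyphenoxy}triisopropylsilane, via free phenol 19 (not isolated)
Conditions: K2CO3 (0.3 equiv), MeOH–THF, rt; solvent exchange; TIPSCl, imidazole, DMF, rt
Reagents that add atoms: triisopropylsilyl chloride, CC(C)[Si](Cl)(C(C)C)C(C)C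
Why: Methanolysis of the aryl ester and silylation of the phenol exchange the electron-poor group needed in steps 11 and 12 for a fluoride-labile one before any hydride or organolithium step; at room temperature the phenoxide should not open the cis ring.

Step 14
Reactants: 20 {4-[(2S,3S)-5-(dimethoxymethyl)-7-methoxy-3-{[(triisopropylsilyl)oxy]methyl}-2,3-dihydro-1-benzofuran-2-yl]-2-methoxyphenoxy}triisopropylsilane
Product: 21 (2S,3S)-7-methoxy-2-{3-methoxy-4-[(triisopropylsilyl)oxy]phenyl}-3-{[(triisopropylsilyl)oxy]methyl}-2,3-dihydro-1-benzofuran-5-carbaldehyde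
Conditions: PPTS (cat.), acetone–H2O (10:1), rt
Reagents that add atoms: water, O
Why: Mild hydrolysis of an electron-rich aryl dimethyl acetal; the weak acid should not ionise the benzylic ether of the cis ring or cleave the TIPS ethers.

Step 15
Reactants: 6 vanillin (4-hydroxy-3-methoxybenzaldehyde)
Product: 22 3-methoxy-4-[(triisopropylsilyl)oxy]benzaldehyde
Conditions: TIPSCl, imidazole, DMF, rt
Reagents that add atoms: triisopropylsilyl chloride, CC(C)[Si](Cl)(C(C)C)C(C)C
Why: Standard silylation of a phenol; the TIPS ether tolerates boron enolates, hydrides and organolithiums and is removed only at the end.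

Step 16
Reactants: 23 4-bromo-2-methoxyphenol; 24 allyl bromide
Product: 25 1-(allyloxy)-4-bromo-2-methoxybenzene
Conditions: K2CO3, acetone, reflux
Reagents that add atoms: none
Why: Williamson ether synthesis at the phenol.

Step 17
Reactants: 25 1-(allyloxy)-4-bromo-2-methoxybenzene
Product: 26 2-allyl-4-bromo-6-methoxyphenol
Conditions: N,N-diethylaniline, 200 °C
Reagents that add atoms: none
Why: Aromatic Claisen rearrangement; the allyl group can only move to the one free ortho position, which places the future side-chain carbon next to the phenol.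

Step 18
Reactants: 26 2-allyl-4-bromo-6-methoxyphenol
Product: 27 (2-allyl-4-bromo-6-methoxyphenoxy)triisopropylsilane
Conditions: TIPSCl, imidazole, DMAP (cat.), DMF, 60 °C
Reagents that add atoms: triisopropylsilyl chloride, CC(C)[Si](Cl)(C(C)C)C(C)C
Why: Silylation of the hindered phenol, helped by warming and a nucleophilic catalyst.

Step 19
Reactants: 27 (2-allyl-4-bromo-6-methoxyphenoxy)triisopropylsilane
Product: 28 2-{5-bromo-3-methoxy-2-[(triisopropylsilyl)oxy]phenyl}acetic acid
Conditions: OsO4 (1 mol %), KHSO5 (Oxone, 4 equiv), DMF, rt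
Reagents that add atoms: potassium peroxymonosulfate, [K+].OOS(=O)(=O)[O-]
Why: Osmium-catalysed oxidative cleavage of the terminal alkene directly to the carboxylic acid with loss of one carbon; aryl bromide and aryl silyl ether are inert.

Step 20
Reactants: 28 2-{5-bromo-3-methoxy-2-[(triisopropylsilyl)oxy]phenyl}acetic acid; 29 (R)-4-benzyl-1,3-oxazolidin-2-one
Product: 31 (R)-4-benzyl-3-(2-{5-bromo-3-methoxy-2-[(triisopropylsilyl)oxy]phenyl}acetyl)-1,3-oxazolidin-2-one, via mixed pivalic anhydride 30 (not isolated)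
Conditions: PivCl, Et3N, THF, −20 °C; then 29, LiCl, rt
Reagents that add atoms: none
Why: N-acylation of the oxazolidinone through the mixed anhydride under LiCl/Et3N activation, which avoids strong base on the arylacetic acid.

Step 21
Reactants: 31 (R)-4-benzyl-3-(2-{5-bromo-3-methoxy-2-[(triisopropylsilyl)oxy]phenyl}acetyl)-1,3-oxazolidin-2-one; 22 3-methoxy-4-[(triisopropylsilyl)oxy]benzaldehyde
Product: 33 (R)-4-benzyl-3-[(2R,3R)-2-{5-bromo-3-methoxy-2-[(triisopropylsilyl)oxy]phenyl}-3-hydroxy-3-{3-methoxy-4-[(triisopropylsilyl)oxy]phenyl}propanoyl]-1,3-oxazolidin-2-one, via boron enolate 32 (not isolated)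
Conditions: Bu2BOTf, iPr2NEt, CH2Cl2, −78 → 0 °C; then 22, −78 → 0 °C; pH 7 buffer, MeOH, H2O2, 0 °C
Reagents that add atoms: none
Why: Evans syn aldol; the (Z)-boron enolate reacts through a Zimmerman–Traxler transition state on the face away from the benzyl group of the (R)-auxiliary, which sets the aryl-bearing carbon (the future ketone α-carbon) and the carbinol syn, (2R,3R).

Step 22
Reactants: 33 (R)-4-benzyl-3-[(2R,3R)-2-{5-bromo-3-methoxy-2-[(triisopropylsilyl)oxy]phenyl}-3-hydroxy-3-{3-methoxy-4-[(triisopropylsilyl)oxy]phenyl}propanoyl]-1,3-oxazolidin-2-one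
Product: 34 (1R,2S)-2-{5-bromo-3-methoxy-2-[(triisopropylsilyl)oxy]phenyl}-1-{3-methoxy-4-[(triisopropylsilyl)oxy]phenyl}propane-1,3-diol
Conditions: LiBH4, MeOH (1 equiv), THF, 0 °C
Reagents that add atoms: none
Why: Reductive removal of the auxiliary gives the 1,3-diol without touching either stereocenter; the descriptor of the aryl-bearing carbon becomes S only through the change in priorities.

Step 23
Reactants: 34 (1R,2S)-2-{5-bromo-3-methoxy-2-[(triisopropylsilyl)oxy]phenyl}-1-{3-methoxy-4-[(triisopropylsilyl)oxy]phenyl}propane-1,3-diol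
Product: 35 (4R,5S)-5-{5-bromo-3-methoxy-2-[(triisopropylsilyl)oxy]phenyl}-4-{3-methoxy-4-[(triisopropylsilyl)oxy]phenyl}-2,2-dimethyl-1,3-dioxane
Conditions: 2,2-dimethoxypropane, PPTS (cat.), CH2Cl2, rt
Reagents that add atoms: 2,2-dimethoxypropane, COC(C)(C)OC
Why: Acetonide formation ties both hydroxyls of the side chain into one base- and hydride-stable group and keeps the ring A benzylic oxygen from ionising later.

Step 24
Reactants: 35 (4R,5S)-5-{5-bromo-3-methoxy-2-[(triisopropylsilyl)oxy]phenyl}-4-{3-methoxy-4-[(triisopropylsilyl)oxy]phenyl}-2,2-dimethyl-1,3-dioxane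
Product: 37 3-methoxy-5-[(4R,5S)-4-{3-methoxy-4-[(triisopropylsilyl)oxy]phenyl}-2,2-dimethyl-1,3-dioxan-5-yl]-4-[(triisopropylsilyl)oxy]benzaldehyde, via aryllithium 36 (not isolated)
Conditions: n-BuLi, THF, −78 °C; then DMF, −78 → 0 °C; aq. NH4Cl
Reagents that add atoms: N,N-dimethylformamide, CN(C)C=O
Why: Bromine–lithium exchange and formylation; acetonide and silyl ethers are inert to the aryllithium at low temperature.

Step 25
Reactants: 38 (S)-4-benzyl-1,3-oxazolidin-2-one; 39 methyl 4-chloro-4-oxobutanoate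
Product: 40 methyl 4-[(4S)-4-benzyl-2-oxo-1,3-oxazolidin-3-yl]-4-oxobutanoate
Conditions: Et3N, DMAP (cat.), CH2Cl2, 0 °C → rt
Reagents that add atoms: none
Why: N-acylation of the oxazolidinone by the acid chloride gives the succinate unit with one end activated for enolisation.

Step 26
Reactants: 40 methyl 4-[(4S)-4-benzyl-2-oxo-1,3-oxazolidin-3-yl]-4-oxobutanoate; 21 (2S,3S)-7-methoxy-2-{3-methoxy-4-[(triisopropylsilyl)oxy]phenyl}-3-{[(triisopropylsilyl)oxy]methyl}-2,3-dihydro-1-benzofuran-5-carbaldehyde
Product: 42 methyl (3S,4S)-3-{[(4S)-4-benzyl-2-oxo-1,3-oxazolidin-3-yl]carbonyl}-4-(D-aryl)-4-hydroxybutanoate, via boron enolate 41 (not isolated)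
Conditions: Bu2BOTf, iPr2NEt, CH2Cl2, −78 → 0 °C; then 21, −78 → 0 °C; pH 7 buffer, MeOH, H2O2, 0 °C
Reagents that add atoms: none
Why: Evans syn aldol of the succinate imide; only the imide is enolised, and the (S)-auxiliary sets C5 of the future bicycle (S here, R after the later change in priorities) with the ring D carbinol syn to it.

Step 27
Reactants: 42 methyl (3S,4S)-3-{[(4S)-4-benzyl-2-oxo-1,3-oxazolidin-3-yl]carbonyl}-4-(D-aryl)-4-hydroxybutanoate
Product: 44 (4R)-4-[(S)-(D-aryl)(hydroxy)methyl]oxolan-2-one, via hydroxy ester 43 (not isolated)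
Conditions: NaBH4, THF–H2O (4:1), 0 °C → rt
Reagents that add atoms: none
Why: Borohydride in wet THF reduces the N-acyl oxazolidinone but not the methyl ester; the primary alkoxide so formed closes the γ-lactone, so the ring-fusion carbon becomes the β-carbon of a butyrolactone.

Step 28
Reactants: 44 (4R)-4-[(S)-(D-aryl)(hydroxy)methyl]oxolan-2-one; 37 3-methoxy-5-[(4R,5S)-4-{3-methoxy-4-[(triisopropylsilyl)oxy]phenyl}-2,2-dimethyl-1,3-dioxan-5-yl]-4-[(triisopropylsilyl)oxy]benzaldehyde
Product: 46 (3S,4R)-3-[(B-aryl)(hydroxy)methyl]-4-[(S)-(D-aryl)(hydroxy)methyl]oxolan-2-one (both epimers at the ring B carbinol), via lactone dianion 45 (not isolated)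
Conditions: LDA (2.3 equiv), THF, −78 °C; then 37, −78 °C; AcOH quench at −78 °C
Reagents that add atoms: none
Why: Aldol addition of a lactone enolate; the alkoxide–enolate adds to the aldehyde on the face opposite the β-substituent, giving the trans-2,3-disubstituted lactone and so the second ring-fusion stereocenter (C1). The new carbinol forms as an epimer mixture, which does not matter because this centre is ionised in step 30.

Step 29
Reactants: 46 (3S,4R)-3-[(B-aryl)(hydroxy)methyl]-4-[(S)-(D-aryl)(hydroxy)methyl]oxolan-2-one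
Product: 47 (2R,3R)-2-[(B-aryl)(hydroxy)methyl]-3-[(S)-(D-aryl)(hydroxy)methyl]butane-1,4-diol
Conditions: LiAlH4, THF, 0 °C; aq. potassium sodium tartrate
Reagents that add atoms: none
Why: Hydride reduction of the lactone to the 1,4-diol; silyl ethers and the acetonide are inert and no stereocenter is involved.

Step 30
Reactants: 47 (2R,3R)-2-[(B-aryl)(hydroxy)methyl]-3-[(S)-(D-aryl)(hydroxy)methyl]butane-1,4-diol
Product: 48 (1R,2S,5R,6S)-2-(B-aryl)-6-(D-aryl)-3,7-dioxabicyclo[3.3.0]octane
Conditions: CSA (10 mol %), 4 Å molecular sieves, CH2Cl2, −20 → 0 °C; Et3N quench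
Reagents that add atoms: none
Why: Acid-catalysed double cyclodehydration; each benzylic carbinol para to oxygen ionises to a quinone-methide-like cation that is captured 5-exo by the 1,4-related primary hydroxyl. Under kinetic control each aryl group should take the exo position, trans to the neighbouring ring-fusion substituent, so C2 and C6 are set here from the (2R,3R) core. The acetonide and the aryl ether of the cis ring should not ionise under catalytic acid at low temperature.

Step 31
Reactants: 48 (1R,2S,5R,6S)-2-(B-aryl)-6-(D-aryl)-3,7-dioxabicyclo[3.3.0]octane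
Product: 49 (1R,2S)-2-{5-[(1R,2S,5R,6S)-6-(D-aryl)-3,7-dioxabicyclo[3.3.0]octan-2-yl]-3-methoxy-2-[(triisopropylsilyl)oxy]phenyl}-1-{3-methoxy-4-[(triisopropylsilyl)oxy]phenyl}propane-1,3-diol
Conditions: AcOH–THF–H2O (3:1:1), 40 °C
Reagents that add atoms: none
Why: Hydrolysis of the acetonide with a weak acid that should not ionise the benzylic ethers; TIPS ethers are stable under these conditions.

Step 32
Reactants: 49 (1R,2S)-2-{5-[(1R,2S,5R,6S)-6-(D-aryl)-3,7-dioxabicyclo[3.3.0]octan-2-yl]-3-methoxy-2-[(triisopropylsilyl)oxy]phenyl}-1-{3-methoxy-4-[(triisopropylsilyl)oxy]phenyl}propane-1,3-diol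
Product: 50 (2S)-2-{5-[(1R,2S,5R,6S)-6-(D-aryl)-3,7-dioxabicyclo[3.3.0]octan-2-yl]-3-methoxy-2-[(triisopropylsilyl)oxy]phenyl}-3-hydroxy-1-{3-methoxy-4-[(triisopropylsilyl)oxy]phenyl}propan-1-one
Conditions: MnO2 (activated, excess), CH2Cl2, rt
Reagents that add atoms: none
Why: MnO2 oxidises benzylic alcohols and leaves the primary aliphatic hydroxyl; the neutral heterogeneous conditions should keep the now acidic α-stereocenter from epimerising, and all phenols are silylated.

Step 33
Reactants: 50 (2S)-2-{5-[(1R,2S,5R,6S)-6-(D-aryl)-3,7-dioxabicyclo[3.3.0]octan-2-yl]-3-methoxy-2-[(triisopropylsilyl)oxy]phenyl}-3-hydroxy-1-{3-methoxy-4-[(triisopropylsilyl)oxy]phenyl}propan-1-one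
Product: 51 CNP0174045.1, (2S)-3-hydroxy-1-(4-hydroxy-3-methoxyphenyl)-2-{2-hydroxy-5-[(1R,2S,5R,6S)-6-[(2S,3S)-2-(4-hydroxy-3-methoxyphenyl)-3-(hydroxymethyl)-7-methoxy-2,3-dihydro-1-benzofuran-5-yl]-3,7-dioxabicyclo[3.3.0]octan-2-yl]-3-methoxyphenyl}propan-1-one
Conditions: HF·pyridine, pyridine, THF, 0 °C → rt
Reagents that add atoms: none
Why: Global desilylation with pyridine-buffered HF; the non-basic medium avoids enolisation, retro-aldol cleavage and dehydration of the β-hydroxy ketone and is too weakly acidic to ionise the benzylic ethers.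

## Compound list

1 | rac-but-3-yne-1,2-diol | C#CC(O)CO | starting material
2 | rac-1-[(triisopropylsilyl)oxy]but-3-yn-2-ol | C#CC(O)CO[Si](C(C)C)(C(C)C)C(C)C | intermediate
3 | (R)-1-[(triisopropylsilyl)oxy]but-3-yn-2-yl acetate | C#C[C@@H](OC(C)=O)CO[Si](C(C)C)(C(C)C)C(C)C | intermediate
4 | (R)-1-[(triisopropylsilyl)oxy]but-3-yn-2-ol | C#C[C@@H](O)CO[Si](C(C)C)(C(C)C)C(C)C | intermediate
5 | (R)-1-[(triisopropylsilyl)oxy]but-3-yn-2-yl methanesulfonate | C#C[C@@H](OS(C)(=O)=O)CO[Si](C(C)C)(C(C)C)C(C)C | intermediate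
6 | vanillin (4-hydroxy-3-methoxybenzaldehyde) | COc1cc(C=O)ccc1O | starting material
7 | 4-formyl-2-methoxyphenyl pivalate | COc1cc(C=O)ccc1OC(=O)C(C)(C)C | intermediate
8 | ethyl[(M)-4-(triisopropylsilyloxy)buta-1,2-dien-1-yl]zinc (formed in the flask) | CC[Zn]C([H])=[C@]=C([H])CO[Si](C(C)C)(C(C)C)C(C)C | intermediate
9 | 4-[(1R,2S)-1-hydroxy-2-{[(triisopropylsilyl)oxy]methyl}but-3-yn-1-yl]-2-methoxyphenyl pivalate (anti) | COc1cc(ccc1OC(=O)C(C)(C)C)[C@H](O)[C@H](CO[Si](C(C)C)(C(C)C)C(C)C)C#C | intermediate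
10 | 4-methoxy-6-methyl-2H-pyran-2-one | COC1=CC(=O)OC(C)=C1 | starting material
11 | 4-methoxy-2-oxo-2H-pyran-6-carbaldehyde | COC1=CC(=O)OC(C=O)=C1 | intermediate
12 | 6-(dimethoxymethyl)-4-methoxy-2H-pyran-2-one | COC(OC)C1=CC(OC)=CC(=O)O1 | intermediate
13 | 3-bromo-6-(dimethoxymethyl)-4-methoxy-2H-pyran-2-one | COC(OC)C1=CC(OC)=C(Br)C(=O)O1 | intermediate
14 | 6-(dimethoxymethyl)-4-methoxy-3-(4,4,5,5-tetramethyl-1,3,2-dioxaborolan-2-yl)-2H-pyran-2-one (formed in the flask) | COC(OC)C1=CC(OC)=C(B2OC(C)(C)C(C)(C)O2)C(=O)O1 | intermediate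
15 | 6-(dimethoxymethyl)-3-hydroxy-4-methoxy-2H-pyran-2-one | COC(OC)C1=CC(OC)=C(O)C(=O)O1 | intermediate
16 | 4-[(1S,2S)-1-{[6-(dimethoxymethyl)-4-methoxy-2-oxo-2H-pyran-3-yl]oxy}-2-{[(triisopropylsilyl)oxy]methyl}but-3-yn-1-yl]-2-methoxyphenyl pivalate (syn ether) | COC(OC)C1=CC(OC)=C(O[C@H](c2ccc(OC(=O)C(C)(C)C)c(OC)c2)[C@H](CO[Si](C(C)C)(C(C)C)C(C)C)C#C)C(=O)O1 | intermediate
17 | bridged 2-oxabicyclo[2.2.2]octa-5,7-dien-3-one cycloadduct with fused dihydrofuran ring (both bridgehead diastereomers, formed in the flask) | O=C1OC2(C(OC)OC)C=C(OC)C1(O[C@H](c4ccc(OC(=O)C(C)(C)C)c(OC)c4)[C@@H]3CO[Si](C(C)C)(C(C)C)C(C)C)C3=C2 | intermediate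
18 | 4-[(2S,3S)-5-(dimethoxymethyl)-7-methoxy-3-{[(triisopropylsilyl)oxy]methyl}-2,3-dihydro-1-benzofuran-2-yl]-2-methoxyphenyl pivalate (cis) | COC(OC)c1cc(OC)c2c(c1)[C@@H](CO[Si](C(C)C)(C(C)C)C(C)C)[C@@H](c1ccc(OC(=O)C(C)(C)C)c(OC)c1)O2 | intermediate
19 | 4-[(2S,3S)-5-(dimethoxymethyl)-7-methoxy-3-{[(triisopropylsilyl)oxy]methyl}-2,3-dihydro-1-benzofuran-2-yl]-2-methoxyphenol (formed in the flask) | COC(OC)c1cc(OC)c2c(c1)[C@@H](CO[Si](C(C)C)(C(C)C)C(C)C)[C@@H](c1ccc(O)c(OC)c1)O2 | intermediate
20 | {4-[(2S,3S)-5-(dimethoxymethyl)-7-methoxy-3-{[(triisopropylsilyl)oxy]methyl}-2,3-dihydro-1-benzofuran-2-yl]-2-methoxyphenoxy}triisopropylsilane | COC(OC)c1cc(OC)c2c(c1)[C@@H](CO[Si](C(C)C)(C(C)C)C(C)C)[C@@H](c1ccc(O[Si](C(C)C)(C(C)C)C(C)C)c(OC)c1)O2 | intermediate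
21 | (2S,3S)-7-methoxy-2-{3-methoxy-4-[(triisopropylsilyl)oxy]phenyl}-3-{[(triisopropylsilyl)oxy]methyl}-2,3-dihydro-1-benzofuran-5-carbaldehyde | O=Cc1cc(OC)c2c(c1)[C@@H](CO[Si](C(C)C)(C(C)C)C(C)C)[C@@H](c1ccc(O[Si](C(C)C)(C(C)C)C(C)C)c(OC)c1)O2 | intermediate
22 | 3-methoxy-4-[(triisopropylsilyl)oxy]benzaldehyde | COc1cc(C=O)ccc1O[Si](C(C)C)(C(C)C)C(C)C | intermediate
23 | 4-bromo-2-methoxyphenol | COc1cc(Br)ccc1O | starting material
24 | allyl bromide | C=CCBr | starting material
25 | 1-(allyloxy)-4-bromo-2-methoxybenzene | COc1cc(Br)ccc1OCC=C | intermediate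
26 | 2-allyl-4-bromo-6-methoxyphenol | COc1cc(Br)cc(CC=C)c1O | intermediate
27 | (2-allyl-4-bromo-6-methoxyphenoxy)triisopropylsilane | COc1cc(Br)cc(CC=C)c1O[Si](C(C)C)(C(C)C)C(C)C | intermediate
28 | 2-{5-bromo-3-methoxy-2-[(triisopropylsilyl)oxy]phenyl}acetic acid | COc1cc(Br)cc(CC(=O)O)c1O[Si](C(C)C)(C(C)C)C(C)C | intermediate
29 | (R)-4-benzyl-1,3-oxazolidin-2-one | O=C1N[C@H](Cc2ccccc2)CO1 | starting material
30 | 2-{5-bromo-3-methoxy-2-[(triisopropylsilyl)oxy]phenyl}acetic pivalic anhydride (formed in the flask) | COc1cc(Br)cc(CC(=O)OC(=O)C(C)(C)C)c1O[Si](C(C)C)(C(C)C)C(C)C | intermediate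
31 | (R)-4-benzyl-3-(2-{5-bromo-3-methoxy-2-[(triisopropylsilyl)oxy]phenyl}acetyl)-1,3-oxazolidin-2-one | COc1cc(Br)cc(CC(=O)N2[C@H](Cc3ccccc3)COC2=O)c1O[Si](C(C)C)(C(C)C)C(C)C | intermediate
32 | (Z)-dibutylboron enolate of 31 (formed in the flask) | CCCCB(CCCC)O/C(=C\c1cc(Br)cc(OC)c1O[Si](C(C)C)(C(C)C)C(C)C)N1[C@H](Cc2ccccc2)COC1=O | intermediate
33 | (R)-4-benzyl-3-[(2R,3R)-2-{5-bromo-3-methoxy-2-[(triisopropylsilyl)oxy]phenyl}-3-hydroxy-3-{3-methoxy-4-[(triisopropylsilyl)oxy]phenyl}propanoyl]-1,3-oxazolidin-2-one | O=C(N1[C@H](Cc2ccccc2)COC1=O)[C@H](c1cc(Br)cc(OC)c1O[Si](C(C)C)(C(C)C)C(C)C)[C@@H](O)c1ccc(O[Si](C(C)C)(C(C)C)C(C)C)c(OC)c1 | intermediate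
34 | (1R,2S)-2-{5-bromo-3-methoxy-2-[(triisopropylsilyl)oxy]phenyl}-1-{3-methoxy-4-[(triisopropylsilyl)oxy]phenyl}propane-1,3-diol | OC[C@H](c1cc(Br)cc(OC)c1O[Si](C(C)C)(C(C)C)C(C)C)[C@@H](O)c1ccc(O[Si](C(C)C)(C(C)C)C(C)C)c(OC)c1 | intermediate
35 | (4R,5S)-5-{5-bromo-3-methoxy-2-[(triisopropylsilyl)oxy]phenyl}-4-{3-methoxy-4-[(triisopropylsilyl)oxy]phenyl}-2,2-dimethyl-1,3-dioxane | CC1(C)OC[C@H](c2cc(Br)cc(OC)c2O[Si](C(C)C)(C(C)C)C(C)C)[C@@H](O1)c3ccc(O[Si](C(C)C)(C(C)C)C(C)C)c(OC)c3 | intermediate
36 | aryllithium from 35 by bromine–lithium exchange (formed in the flask) | CC1(C)OC[C@H](c2cc([Li])cc(OC)c2O[Si](C(C)C)(C(C)C)C(C)C)[C@@H](O1)c3ccc(O[Si](C(C)C)(C(C)C)C(C)C)c(OC)c3 | intermediate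
37 | 3-methoxy-5-[(4R,5S)-4-{3-methoxy-4-[(triisopropylsilyl)oxy]phenyl}-2,2-dimethyl-1,3-dioxan-5-yl]-4-[(triisopropylsilyl)oxy]benzaldehyde | CC1(C)OC[C@H](c2cc(C=O)cc(OC)c2O[Si](C(C)C)(C(C)C)C(C)C)[C@@H](O1)c3ccc(O[Si](C(C)C)(C(C)C)C(C)C)c(OC)c3 | intermediate
38 | (S)-4-benzyl-1,3-oxazolidin-2-one | O=C1N[C@@H](Cc2ccccc2)CO1 | starting material
39 | methyl 4-chloro-4-oxobutanoate | COC(=O)CCC(=O)Cl | starting material
40 | methyl 4-[(4S)-4-benzyl-2-oxo-1,3-oxazolidin-3-yl]-4-oxobutanoate | COC(=O)CCC(=O)N1[C@@H](Cc2ccccc2)COC1=O | intermediate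
41 | (Z)-dibutylboron enolate of 40 (formed in the flask) | CCCCB(CCCC)O/C(=C\CC(=O)OC)N1[C@@H](Cc2ccccc2)COC1=O | intermediate
42 | methyl (3S,4S)-3-{[(4S)-4-benzyl-2-oxo-1,3-oxazolidin-3-yl]carbonyl}-4-(D-aryl)-4-hydroxybutanoate | COC(=O)C[C@H](C(=O)N1[C@@H](Cc2ccccc2)COC1=O)[C@H](O)c3cc(OC)c4c(c3)[C@@H](CO[Si](C(C)C)(C(C)C)C(C)C)[C@@H](c5ccc(O[Si](C(C)C)(C(C)C)C(C)C)c(OC)c5)O4 | intermediate
43 | methyl (3R,4S)-4-(D-aryl)-4-hydroxy-3-(hydroxymethyl)butanoate (formed in the flask) | COC(=O)C[C@H](CO)[C@H](O)c3cc(OC)c4c(c3)[C@@H](CO[Si](C(C)C)(C(C)C)C(C)C)[C@@H](c5ccc(O[Si](C(C)C)(C(C)C)C(C)C)c(OC)c5)O4 | intermediate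
44 | (4R)-4-[(S)-(D-aryl)(hydroxy)methyl]oxolan-2-one | O=C1C[C@H](CO1)[C@H](O)c3cc(OC)c4c(c3)[C@@H](CO[Si](C(C)C)(C(C)C)C(C)C)[C@@H](c5ccc(O[Si](C(C)C)(C(C)C)C(C)C)c(OC)c5)O4 | intermediate
45 | dilithium alkoxide–enolate of 44 (formed in the flask) | [Li]OC1=C[C@H](CO1)[C@H](O[Li])c3cc(OC)c4c(c3)[C@@H](CO[Si](C(C)C)(C(C)C)C(C)C)[C@@H](c5ccc(O[Si](C(C)C)(C(C)C)C(C)C)c(OC)c5)O4 | intermediate
46 | (3S,4R)-3-[(B-aryl)(hydroxy)methyl]-4-[(S)-(D-aryl)(hydroxy)methyl]oxolan-2-one (trans lactone, both epimers at the ring B carbinol) | O=C1[C@H](C(O)c2cc(OC)c(O[Si](C(C)C)(C(C)C)C(C)C)c(c2)[C@H]3COC(C)(C)O[C@H]3c6ccc(O[Si](C(C)C)(C(C)C)C(C)C)c(OC)c6)[C@H](CO1)[C@H](O)c7cc(OC)c8c(c7)[C@@H](CO[Si](C(C)C)(C(C)C)C(C)C)[C@@H](c9ccc(O[Si](C(C)C)(C(C)C)C(C)C)c(OC)c9)O8 | intermediate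
47 | (2R,3R)-2-[(B-aryl)(hydroxy)methyl]-3-[(S)-(D-aryl)(hydroxy)methyl]butane-1,4-diol | OC[C@H](C(O)c2cc(OC)c(O[Si](C(C)C)(C(C)C)C(C)C)c(c2)[C@H]3COC(C)(C)O[C@H]3c6ccc(O[Si](C(C)C)(C(C)C)C(C)C)c(OC)c6)[C@H](CO)[C@H](O)c7cc(OC)c8c(c7)[C@@H](CO[Si](C(C)C)(C(C)C)C(C)C)[C@@H](c9ccc(O[Si](C(C)C)(C(C)C)C(C)C)c(OC)c9)O8 | intermediate
48 | (1R,2S,5R,6S)-2-(B-aryl)-6-(D-aryl)-3,7-dioxabicyclo[3.3.0]octane (exo,exo) | CC1(C)OC[C@H](c2cc([C@H]3OC[C@H]4[C@@H]3CO[C@@H]4c5cc(OC)c6c(c5)[C@@H](CO[Si](C(C)C)(C(C)C)C(C)C)[C@@H](c7ccc(O[Si](C(C)C)(C(C)C)C(C)C)c(OC)c7)O6)cc(OC)c2O[Si](C(C)C)(C(C)C)C(C)C)[C@@H](O1)c8ccc(O[Si](C(C)C)(C(C)C)C(C)C)c(OC)c8 | intermediate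
49 | (1R,2S)-2-{5-[(1R,2S,5R,6S)-6-(D-aryl)-3,7-dioxabicyclo[3.3.0]octan-2-yl]-3-methoxy-2-[(triisopropylsilyl)oxy]phenyl}-1-{3-methoxy-4-[(triisopropylsilyl)oxy]phenyl}propane-1,3-diol | OC[C@H](c2cc([C@H]3OC[C@H]4[C@@H]3CO[C@@H]4c5cc(OC)c6c(c5)[C@@H](CO[Si](C(C)C)(C(C)C)C(C)C)[C@@H](c7ccc(O[Si](C(C)C)(C(C)C)C(C)C)c(OC)c7)O6)cc(OC)c2O[Si](C(C)C)(C(C)C)C(C)C)[C@@H](O)c8ccc(O[Si](C(C)C)(C(C)C)C(C)C)c(OC)c8 | intermediate
50 | (2S)-2-{5-[(1R,2S,5R,6S)-6-(D-aryl)-3,7-dioxabicyclo[3.3.0]octan-2-yl]-3-methoxy-2-[(triisopropylsilyl)oxy]phenyl}-3-hydroxy-1-{3-methoxy-4-[(triisopropylsilyl)oxy]phenyl}propan-1-one | OC[C@H](c2cc([C@H]3OC[C@H]4[C@@H]3CO[C@@H]4c5cc(OC)c6c(c5)[C@@H](CO[Si](C(C)C)(C(C)C)C(C)C)[C@@H](c7ccc(O[Si](C(C)C)(C(C)C)C(C)C)c(OC)c7)O6)cc(OC)c2O[Si](C(C)C)(C(C)C)C(C)C)C(=O)c8ccc(O[Si](C(C)C)(C(C)C)C(C)C)c(OC)c8 | intermediate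
51 | CNP0174045.1, (2S)-3-hydroxy-1-(4-hydroxy-3-methoxyphenyl)-2-{2-hydroxy-5-[(1R,2S,5R,6S)-6-[(2S,3S)-2-(4-hydroxy-3-methoxyphenyl)-3-(hydroxymethyl)-7-methoxy-2,3-dihydro-1-benzofuran-5-yl]-3,7-dioxabicyclo[3.3.0]octan-2-yl]-3-methoxyphenyl}propan-1-one | COc1cc(C(=O)[C@H](CO)c2cc([C@H]3OC[C@H]4[C@@H]3CO[C@@H]4c3cc(OC)c4c(c3)[C@@H](CO)[C@@H](c3ccc(O)c(OC)c3)O4)cc(OC)c2O)ccc1O | target

## Step count and least certain steps

Total: 33 steps. Longest linear sequence: 17 steps (from 1 through steps 1 to 4, 6, 11 to 14 and 26 to 33).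

**Step 12 (key step).** The most likely failure is that the cycloaddition is not reached before the substrate decomposes. An electron-rich 3,4-dialkoxypyrone is paired with an unactivated alkyne, so the temperature needed may first break the benzylic C–O bond (ionisation or elimination toward the enyne). Fallback, setting out from 31 and 7 and returning at 21: ring D is taken from the bromoarene already made for ring B, and the five-membered ring is closed at oxygen.
- Boron aldol addition of 31 to 7 (Bu2BOTf, iPr2NEt) should give the syn aldol adduct with the pivalate-protected ring E F1.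
- NaBH4 in wet THF removes the auxiliary to give the 1,3-diol F2.
- TIPSCl and imidazole silylate the primary hydroxyl to give the mono-TIPS ether F3.
- AcOH-buffered TBAF at 0 °C frees only the aryl silyl ether to give the phenol carbinol F4.
- PPh3 and DIAD close the ring by intramolecular Mitsunobu etherification with inversion at the benzylic carbon, turning the syn aldol relation into the cis ring of the 5-bromo dihydrobenzofuran pivalate F5.
- Ester-to-silyl exchange as in step 13 gives the 5-bromo dihydrobenzofuran TIPS ether F6, and bromine–lithium exchange (n-BuLi) followed by DMF gives 21.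

**Step 11.** The most likely failure is loss of configurational fidelity at the benzylic carbon through ionisation of the oxyphosphonium intermediate, or elimination toward the conjugated enyne, because the carbinol is secondary, benzylic and β-branched. Fallback, setting out from 9 and 15 and returning at 16: activation and displacement are separated. MsCl and Et3N at −40 °C convert 9 into the benzylic mesylate F7, which is displaced with inversion by the caesium salt of 15 (Cs2CO3, DMF, 0 °C → rt), a weakly basic oxygen nucleophile. If this also fails, the sequence F1 to F6 above bypasses steps 11 and 12 together.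

**Step 10.** The most likely failure is protodeboronation of the boronate, which sits α to the lactone carbonyl, or opening of the pyrone ring during the peroxide oxidation. Fallback, setting out from 13 and returning at 15: direct palladium-catalysed C–O coupling with benzaldoxime as hydroxide surrogate (Pd2(dba)3, a bulky biarylphosphine, Cs2CO3, DMF, 80 °C). The O-pyronyl benzaldoxime F8 forms and fragments in the flask to 15 and benzonitrile, so no boron intermediate is involved.

**Step 28.** The most likely failure is incomplete or unselective addition, because the alkoxide of the dianion can aggregate, translactonise to the isomeric lactone, or weaken the facial bias of the enolate. Fallback, setting out from 44 and returning at 46: the carbinol is masked first. TESCl and imidazole give the TES-protected lactone F9. Its mono-enolate (LiHMDS, THF, −78 °C) adds to 37 to give the TES-protected trans aldol lactone F10. AcOH–THF–H2O at room temperature removes only the triethylsilyl group and gives 46.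

**Step 30.** The most likely failure is erosion of the exo,exo selectivity by reversible ionisation, together with competing closure between the two benzylic oxygens (2,5-diaryl tetrahydrofuran) and acetal migration. Fallback, setting out from 46 and returning at 48: the two rings are closed one at a time and the ring D side without ionisation.
- Catalytic CSA on 46 should move the lactone to the ring D carbinol oxygen, which keeps its configuration, while the freed primary hydroxyl captures the ring B benzylic cation on the rigid lactone, giving the bicyclic lactone (1S,2S,5R,6S)-2-(B-aryl)-6-(D-aryl)-3,7-dioxabicyclo[3.3.0]octan-8-one F11.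
- LiAlH4 gives the tetrahydrofuran diol F12.
- MsCl and Et3N give the primary mesylate F13 (not isolated), which the benzylic hydroxyl displaces with retention at C6 to give 48.

**Step 32.** The most likely failure is a sluggish heterogeneous oxidation of the hindered secondary benzylic alcohol, with slow oxidation of the primary alcohol on long exposure. Fallback, setting out from 49 and returning at 51: TBSCl and imidazole at 0 °C silylate the primary hydroxyl to give the primary TBS ether F14. Dess–Martin periodinane with pyridine gives the silylated ketone F15. HF·pyridine as in step 33 removes all five silyl groups and gives 51.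

## Further compounds

F1 | step 12 | (R)-4-benzyl-3-[(2R,3R)-2-{5-bromo-3-methoxy-2-[(triisopropylsilyl)oxy]phenyl}-3-hydroxy-3-[3-methoxy-4-(pivaloyloxy)phenyl]propanoyl]-1,3-oxazolidin-2-one | O=C(N1[C@H](Cc2ccccc2)COC1=O)[C@H](c1cc(Br)cc(OC)c1O[Si](C(C)C)(C(C)C)C(C)C)[C@@H](O)c1ccc(OC(=O)C(C)(C)C)c(OC)c1
F2 | step 12 | 4-[(1R,2S)-2-{5-bromo-3-methoxy-2-[(triisopropylsilyl)oxy]phenyl}-1,3-dihydroxypropyl]-2-methoxyphenyl pivalate | OC[C@H](c1cc(Br)cc(OC)c1O[Si](C(C)C)(C(C)C)C(C)C)[C@@H](O)c1ccc(OC(=O)C(C)(C)C)c(OC)c1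
F3 | step 12 | 4-[(1R,2S)-2-{5-bromo-3-methoxy-2-[(triisopropylsilyl)oxy]phenyl}-1-hydroxy-3-[(triisopropylsilyl)oxy]propyl]-2-methoxyphenyl pivalate | CC(C)[Si](C(C)C)(C(C)C)OC[C@H](c1cc(Br)cc(OC)c1O[Si](C(C)C)(C(C)C)C(C)C)[C@@H](O)c1ccc(OC(=O)C(C)(C)C)c(OC)c1
F4 | step 12 | 4-[(1R,2S)-2-(5-bromo-2-hydroxy-3-methoxyphenyl)-1-hydroxy-3-[(triisopropylsilyl)oxy]propyl]-2-methoxyphenyl pivalate | CC(C)[Si](C(C)C)(C(C)C)OC[C@H](c1cc(Br)cc(OC)c1O)[C@@H](O)c1ccc(OC(=O)C(C)(C)C)c(OC)c1
F5 | step 12 | 4-[(2S,3S)-5-bromo-7-methoxy-3-{[(triisopropylsilyl)oxy]methyl}-2,3-dihydro-1-benzofuran-2-yl]-2-methoxyphenyl pivalate | Brc1cc(OC)c2c(c1)[C@@H](CO[Si](C(C)C)(C(C)C)C(C)C)[C@@H](c1ccc(OC(=O)C(C)(C)C)c(OC)c1)O2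
F6 | step 12 | {4-[(2S,3S)-5-bromo-7-methoxy-3-{[(triisopropylsilyl)oxy]methyl}-2,3-dihydro-1-benzofuran-2-yl]-2-methoxyphenoxy}triisopropylsilane | Brc1cc(OC)c2c(c1)[C@@H](CO[Si](C(C)C)(C(C)C)C(C)C)[C@@H](c1ccc(O[Si](C(C)C)(C(C)C)C(C)C)c(OC)c1)O2
F7 | step 11 | 4-[(1R,2S)-1-[(methylsulfonyl)oxy]-2-{[(triisopropylsilyl)oxy]methyl}but-3-yn-1-yl]-2-methoxyphenyl pivalate | COc1cc(ccc1OC(=O)C(C)(C)C)[C@H](OS(C)(=O)=O)[C@H](CO[Si](C(C)C)(C(C)C)C(C)C)C#C
F8 | step 10 | (E)-benzaldehyde O-[6-(dimethoxymethyl)-4-methoxy-2-oxo-2H-pyran-3-yl]oxime | COC(OC)C1=CC(OC)=C(O/N=C/c2ccccc2)C(=O)O1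
F9 | step 28 | (4R)-4-[(S)-(D-aryl)(triethylsilyloxy)methyl]oxolan-2-one | O=C1C[C@H](CO1)[C@H](O[Si](CC)(CC)CC)c3cc(OC)c4c(c3)[C@@H](CO[Si](C(C)C)(C(C)C)C(C)C)[C@@H](c5ccc(O[Si](C(C)C)(C(C)C)C(C)C)c(OC)c5)O4
F10 | step 28 | (3S,4R)-3-[(B-aryl)(hydroxy)methyl]-4-[(S)-(D-aryl)(triethylsilyloxy)methyl]oxolan-2-one | O=C1[C@H](C(O)c2cc(OC)c(O[Si](C(C)C)(C(C)C)C(C)C)c(c2)[C@H]3COC(C)(C)O[C@H]3c6ccc(O[Si](C(C)C)(C(C)C)C(C)C)c(OC)c6)[C@H](CO1)[C@H](O[Si](CC)(CC)CC)c7cc(OC)c8c(c7)[C@@H](CO[Si](C(C)C)(C(C)C)C(C)C)[C@@H](c9ccc(O[Si](C(C)C)(C(C)C)C(C)C)c(OC)c9)O8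
F11 | step 30 | (1S,2S,5R,6S)-2-(B-aryl)-6-(D-aryl)-3,7-dioxabicyclo[3.3.0]octan-8-one | CC1(C)OC[C@H](c2cc([C@H]3OC[C@H]4[C@@H]3C(=O)O[C@@H]4c5cc(OC)c6c(c5)[C@@H](CO[Si](C(C)C)(C(C)C)C(C)C)[C@@H](c7ccc(O[Si](C(C)C)(C(C)C)C(C)C)c(OC)c7)O6)cc(OC)c2O[Si](C(C)C)(C(C)C)C(C)C)[C@@H](O1)c8ccc(O[Si](C(C)C)(C(C)C)C(C)C)c(OC)c8
F12 | step 30 | [(2S,3R,4R)-2-(B-aryl)-4-[(S)-(D-aryl)(hydroxy)methyl]oxolan-3-yl]methanol | CC1(C)OC[C@H](c2cc([C@H]3OC[C@@H]([C@@H]3CO)[C@H](O)c5cc(OC)c6c(c5)[C@@H](CO[Si](C(C)C)(C(C)C)C(C)C)[C@@H](c7ccc(O[Si](C(C)C)(C(C)C)C(C)C)c(OC)c7)O6)cc(OC)c2O[Si](C(C)C)(C(C)C)C(C)C)[C@@H](O1)c8ccc(O[Si](C(C)C)(C(C)C)C(C)C)c(OC)c8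
F13 | step 30 | [(2S,3R,4R)-2-(B-aryl)-4-[(S)-(D-aryl)(hydroxy)methyl]oxolan-3-yl]methyl methanesulfonate | CC1(C)OC[C@H](c2cc([C@H]3OC[C@@H]([C@@H]3COS(C)(=O)=O)[C@H](O)c5cc(OC)c6c(c5)[C@@H](CO[Si](C(C)C)(C(C)C)C(C)C)[C@@H](c7ccc(O[Si](C(C)C)(C(C)C)C(C)C)c(OC)c7)O6)cc(OC)c2O[Si](C(C)C)(C(C)C)C(C)C)[C@@H](O1)c8ccc(O[Si](C(C)C)(C(C)C)C(C)C)c(OC)c8
F14 | step 32 | (1R,2S)-3-[(tert-butyldimethylsilyl)oxy]-2-{5-[(1R,2S,5R,6S)-6-(D-aryl)-3,7-dioxabicyclo[3.3.0]octan-2-yl]-3-methoxy-2-[(triisopropylsilyl)oxy]phenyl}-1-{3-methoxy-4-[(triisopropylsilyl)oxy]phenyl}propan-1-ol | CC(C)(C)[Si](C)(C)OC[C@H](c2cc([C@H]3OC[C@H]4[C@@H]3CO[C@@H]4c5cc(OC)c6c(c5)[C@@H](CO[Si](C(C)C)(C(C)C)C(C)C)[C@@H](c7ccc(O[Si](C(C)C)(C(C)C)C(C)C)c(OC)c7)O6)cc(OC)c2O[Si](C(C)C)(C(C)C)C(C)C)[C@@H](O)c8ccc(O[Si](C(C)C)(C(C)C)C(C)C)c(OC)c8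
F15 | step 32 | (2S)-3-[(tert-butyldimethylsilyl)oxy]-2-{5-[(1R,2S,5R,6S)-6-(D-aryl)-3,7-dioxabicyclo[3.3.0]octan-2-yl]-3-methoxy-2-[(triisopropylsilyl)oxy]phenyl}-1-{3-methoxy-4-[(triisopropylsilyl)oxy]phenyl}propan-1-one | CC(C)(C)[Si](C)(C)OC[C@H](c2cc([C@H]3OC[C@H]4[C@@H]3CO[C@@H]4c5cc(OC)c6c(c5)[C@@H](CO[Si](C(C)C)(C(C)C)C(C)C)[C@@H](c7ccc(O[Si](C(C)C)(C(C)C)C(C)C)c(OC)c7)O6)cc(OC)c2O[Si](C(C)C)(C(C)C)C(C)C)C(=O)c8ccc(O[Si](C(C)C)(C(C)C)C(C)C)c(OC)c8
A1 | alternative 1 | 5-bromo-3-methoxy-2-(trimethylsilyl)phenyl trifluoromethanesulfonate | COc1cc(Br)cc(OS(=O)(=O)C(F)(F)F)c1[Si](C)(C)C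
A2 | alternative 1 | methyl 2-(2-acetyl-5-bromo-3-methoxyphenyl)acetate | COC(=O)Cc1cc(Br)cc(OC)c1C(C)=O
A3 | alternative 2 | (2R,3R)-2-(3-bromo-4-hydroxy-5-methoxybenzyl)-3-{[(2S,3S)-7-methoxy-2-[3-methoxy-4-(tosyloxy)phenyl]-3-{[(triisopropylsilyl)oxy]methyl}-2,3-dihydro-1-benzofuran-5-yl]methyl}butane-1,4-diol | COc1cc(C[C@@H](CO)[C@H](CO)Cc2cc(OC)c3c(c2)[C@@H](CO[Si](C(C)C)(C(C)C)C(C)C)[C@@H](c2ccc(OS(=O)(=O)c4ccc(C)cc4)c(OC)c2)O3)cc(Br)c1O
A4 | alternative 2 | 2-bromo-6-methoxy-4-[(1R,2S,5R,6S)-6-{(2S,3S)-7-methoxy-2-[3-methoxy-4-(tosyloxy)phenyl]-3-{[(triisopropylsilyl)oxy]methyl}-2,3-dihydro-1-benzofuran-5-yl}-3,7-dioxabicyclo[3.3.0]octan-2-yl]phenol | COc1cc([C@H]2OC[C@H]3[C@@H]2CO[C@@H]3c2cc(OC)c3c(c2)[C@@H](CO[Si](C(C)C)(C(C)C)C(C)C)[C@@H](c2ccc(OS(=O)(=O)c4ccc(C)cc4)c(OC)c2)O3)cc(Br)c1O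
A5 | alternative 3 | (5R)-5-{[(1R,2S,5R)-2-isopropyl-5-methylcyclohexyl]oxy}furan-2(5H)-one | O=C1C=C[C@@H](O1)O[C@@H]2C[C@H](C)CC[C@H]2C(C)C
A6 | alternative 3 | trans-3-[(4-benzyloxy-3-bromo-5-methoxyphenyl)(hydroxy)methyl]-4-[2-(ring D aryl)-1,3-dithian-2-yl]-5-(menthyloxy)oxolan-2-one (ring E as benzyl ether) | O=C1O[C@@H](O[C@@H]2C[C@H](C)CC[C@H]2C(C)C)[C@H](C2(SCCCS2)c2cc(OC)c3c(c2)[C@@H](CO[Si](C(C)C)(C(C)C)C(C)C)[C@@H](c2ccc(OCc4ccccc4)c(OC)c2)O3)[C@H]1[C@@H](O)c1cc(OC)c(OCc2ccccc2)c(Br)c1
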